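Time runs unevenly in this flask, so on the repeat watch how the fall of the electrophile slows as free nucleophile is lost. Friday's run is this same flask, followed so far.

- Friday's: electrophile 0.50 M; nucleophile 3 equiv; the very flask that is asked about, followed so far
- flask: electrophile 0.50 M; nucleophile 3.00 equiv; time 40 min

Friday's run (percent of the electrophile charged)

| time / min | electrophile / % | product / % |
|---|---|---|
| 1.33 | 84.7 | 15.0 |
| 4.00 | 62.6 | 36.2 |
| 8.00 | 42.6 | 55.2 |
| 12.0 | 31.0 | 67.5 |
| 15.0 | 25.6 | 73.0 |

(standard deviation of a reading: 0.3 percentage points)

- acid set free is meant together with its idle adduct
- reactions considered so far: nucleophile + acid set free <-> protonated nucleophile; electrophile + nucleophile -> acid set free + product; electrophile + acid set free <-> idle adduct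
- the earlier runs do not show how much of nucleophile is bound; that part of a forecast is a guess

- part of the electrophile that has reacted at 40 min
- share of the unused nucleophile that is free and not bound as protonated nucleophile, at 40 min

Read the table row against row. Charge one nucleophile per electrophile reacted, and the integrated second-order constant slides from 0.0838 L mol⁻¹ min⁻¹ at 4.00 min to 0.0718 L mol⁻¹ min⁻¹ at 15.0 min, a lower value. Charge two, one into product and one bound to the acid set free, and the same rows give 0.0908 L mol⁻¹ min⁻¹ and 0.0903 L mol⁻¹ min⁻¹, level within the reading. Take the later value as the toll constant, the second-order constant read with two nucleophile lost per electrophile reacted. It is indirect: these runs do not show c(protonated nucleophile).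

Carry it to 40 min. The integrated law leaves 6.15% of the electrophile, so I reckon 93.9% reacted. Put that back in: c(nucleophile) is 0.561 M, which is 54.5% of the unused nucleophile.

The forecast gives 94% against my 93.9% and 57% against my 54.5%, holding that “binding looks nearly complete”.

The flask gives 93.9% and 60.5%.

    nucleophile + acid set free ⇌ protonated nucleophile, settled at all times (K = 12.0 L mol⁻¹)
    electrophile + nucleophile → acid set free + product (k = 0.0870 L mol⁻¹ min⁻¹)
    electrophile + acid set free ⇌ idle adduct, settled at all times (K = 2.00 L mol⁻¹)

At 40.0 min this flask holds c(nucleophile) at 0.625 M, above my 0.561 M; on that amount the toll constant, a reading from Friday's run, estimates a pseudo-first-order running half-life of the electrophile of 12.3 min, against the 13 min the step has at that time, while the nucleophile's half-life by the same step is 4.4 h, far longer. The neighbour flask charged with 1.20 equiv of nucleophile keeps 24% of it free at that time, so the toll constant estimates its running half-life at 52.7 min and the constant of the scheme gives 54.8 min, longer than the 40 min, and 35% of its electrophile is still there.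

(The readings were computed from invented constants; noise was put on by code.)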